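**Plan**

1. Retrosynthesis: the four phenols are unmasked last and the C3=C4 double bond is put in by dehydrogenation. This leaves a saturated bicyclo[3.2.1]octane-2,8-dione, whose six-membered ring C1–C2–C3–C4–C5–C8 is cut at C1–C2 and C4–C5.
2. The cut is possible because the C8 ketone has both α-carbons (C1, C5) inside the cyclopentanone ring C1–C7–C6–C5–C8. C2=O is 1,3 to C8=O (acylation retron), and C4 is β to C2=O and bonded to C5 (conjugate-addition retron). The bridge C2–C3–C4 is therefore a dienoyl 1,3-biselectrophile and the cyclopentanone an α,α′-bisnucleophile: a formal (3+3) annulation.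
3. Forward: a purchased chiral cyclopentadienone equivalent receives the two aryl groups by two anti-selective 1,4-additions. The second addition fixes the enolate position, which is stored as an enol triflate and passed on to a regiodefined morpholine enamine (temporary activating group, lost on hydrolysis).
4. The six-membered ring, the side chain and both bridgehead centres then arise in one enamine/acid chloride cascade. The chain enters one oxidation level low (dienoyl, not enynoyl, which would divert to a fused 2-pyranone) and is corrected by a Saegusa–Ito oxidation.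
5. Stereochemistry: C7 comes from the (R)-silyloxy enone, C6 from anti addition next to C7, C5 from attack anti to C6, and C1 from the geometric constraint of the bridge. The E styryl bond comes from 4-methoxycinnamaldehyde.

Key step: step 6

Remark: locants C1–C8 are those of the target bicycle (C1, C5 bridgeheads; C2, C8 carbonyls; C4 styryl-bearing; C6 carries the 3,5-dioxygenated ring, C7 the 4-oxygenated ring). C4 is expected as a mixture of epimers in 14–17, is drawn without configuration there, and is erased in step 7.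

**Step 1**
Reactants: 1 (R)-4-[(tert-butyldimethylsilyl)oxy]cyclopent-2-en-1-one; 2 4-methoxyphenylmagnesium bromide
Product: 4 (R)-4-(4-methoxyphenyl)cyclopent-2-en-1-one, via trans silyloxy ketone 3 (not isolated)
Conditions: 2 (1.3 equiv), CuBr·SMe2 (10 mol %), THF, −78 °C; pH 7 buffer; crude 3, DBU, CH2Cl2, 0 °C
Reagents that add atoms: none
Why: Copper-catalysed conjugate addition of the aryl Grignard reagent should occur anti to the C4 silyloxy group of 1 (substrate control) to give trans ketone 3, and DBU-induced E1cB loss of silanolate then moves the enone so that the aryl-bearing carbon becomes C4 of 4 with (R) configuration, the silyloxy enone serving as a chiral cyclopentadienone equivalent.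

**Step 2**
Reactants: 4 (R)-4-(4-methoxyphenyl)cyclopent-2-en-1-one; 5 3,5-dimethoxyphenylmagnesium chloride
Product: 7 (3S,4R)-3-(3,5-dimethoxyphenyl)-4-(4-methoxyphenyl)cyclopent-1-en-1-yl trifluoromethanesulfonate, via chloromagnesium enolate 6 (not isolated)
Conditions: 5 (1.5 equiv), CuI (15 mol %), LiCl (30 mol %), THF, −78 to −40 °C; then N-(5-chloropyridin-2-yl)bis(trifluoromethanesulfonyl)imide, −78 to 0 °C
Reagents that add atoms: N-(5-chloropyridin-2-yl)bis(trifluoromethanesulfonyl)imide, FC(F)(F)S(=O)(=O)N(c1ccc(Cl)cn1)S(=O)(=O)C(F)(F)F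
Why: Copper-catalysed conjugate addition anti to the C4 aryl group should set the second stereocentre trans (substrate control) and leave enolate 6 only on the side of the new aryl group, where O-sulfonylation (conjugate addition–enolate trapping) freezes the double-bond position as enol triflate 7.

**Step 3**
Reactants: 7 (3S,4R)-3-(3,5-dimethoxyphenyl)-4-(4-methoxyphenyl)cyclopent-1-en-1-yl trifluoromethanesulfonate
Product: 8 4-[(3S,4R)-3-(3,5-dimethoxyphenyl)-4-(4-methoxyphenyl)cyclopent-1-en-1-yl]morpholine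
Conditions: morpholine (1.2 equiv), Pd(OAc)2 (5 mol %), rac-BINAP (7.5 mol %), Cs2CO3 (1.5 equiv), toluene, 80 °C, argon; filtered and used crude
Reagents that add atoms: morpholine, C1COCCN1
Why: Palladium-catalysed C–N cross-coupling of an alkenyl triflate with a secondary amine (Buchwald–Hartwig-type enamine synthesis) should replace the triflate by morpholine with the double bond kept in place, because no acid is present to equilibrate the enamine, and no stereocentre is touched.

**Step 4**
Reactants: 9 (E)-4-methoxycinnamaldehyde; 10 malonic acid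
Product: 11 (2E,4E)-5-(4-methoxyphenyl)penta-2,4-dienoic acid
Conditions: pyridine, piperidine (cat.), 90 °C
Reagents that add atoms: none
Why: Knoevenagel–Doebner condensation with decarboxylation should give the new double bond as the (2E) isomer under thermodynamic control while the (4E) bond of 9 is retained.

**Step 5**
Reactants: 11 (2E,4E)-5-(4-methoxyphenyl)penta-2,4-dienoic acid
Product: 12 (2E,4E)-5-(4-methoxyphenyl)penta-2,4-dienoyl chloride
Conditions: (COCl)2 (1.2 equiv), DMF (cat.), CH2Cl2, 0 °C to rt; evaporated and used directly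
Reagents that add atoms: oxalyl chloride, ClC(=O)C(=O)Cl
Why: Acid chloride formation through the catalytic Vilsmeier-type chloroiminium species is standard for 5-aryl-2,4-dienoic acids and should leave the diene geometry untouched.

**Step 6**
Reactants: 8 4-[(3S,4R)-3-(3,5-dimethoxyphenyl)-4-(4-methoxyphenyl)cyclopent-1-en-1-yl]morpholine; 12 (2E,4E)-5-(4-methoxyphenyl)penta-2,4-dienoyl chloride
Product: 16 (1R,5R,6S,7S)-6-(3,5-dimethoxyphenyl)-7-(4-methoxyphenyl)-4-[(E)-2-(4-methoxyphenyl)ethenyl]bicyclo[3.2.1]octane-2,8-dione (C4 epimers), via N-acylenammonium chloride 13 (not isolated), via iminium ketene chloride 14 (not isolated), via bicyclic iminium chloride 15 (not isolated)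
Conditions: 8 added to 12 (1.1 equiv), toluene, −20 °C, then 90 °C, 4 h; then H2O, rt
Reagents that add atoms: water, O
Why: N-acylation of enamine 8 by 12 gives salt 13, a chair-like 3-aza-Cope shift then joins the enamine carbon (future C5) to the β-carbon of the dienoyl unit (C4) and sets free the iminium ketene 14, the iminium tautomerises to the less substituted enamine on the other side of C8, and its carbon (future C1) adds to the ketene carbon C2 to give 15, which water hydrolyses to the C8 ketone. The closest known reaction type is the α,α′-annulation of cyclopentanone and cyclohexanone enamines with acryloyl or crotonoyl chloride to bicyclo[3.2.1]octane-2,8-diones and bicyclo[3.3.1]nonane-2,9-diones. Only one ring is closed, the six-membered ring C1–C2–C3–C4–C5–C8, by a 6-(enolendo)-exo attack of the enamine carbon on the ketene carbonyl carbon, the first C–C bond being made through a six-membered pericyclic transition state without ring formation. C5 is set by approach of the acyl arm anti to the neighbouring C6 aryl group, C1 has no choice because the three-carbon tether can only reach the face that already carries the C4–C5 bond (which places the bridge cis to the C7 aryl group), and C4 is left as a mixture that step 7 erases. The step needs the regiochemistry C4 to C5 and C2 to C1, which rests on the double bond of 8 staying where the triflate was: 8 is added to an excess of 12 at −20 °C so that every nitrogen is quaternised before any proton source can move the double bond. Carbon rather than heteroatom acylation in the closing stage is secured by the tertiary nitrogen, which cannot retain an acyl group, and the preference of the iminium for the less substituted enamine should keep C5 from epimerising.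

**Step 7**
Reactants: 16 (1R,5R,6S,7S)-6-(3,5-dimethoxyphenyl)-7-(4-methoxyphenyl)-4-[(E)-2-(4-methoxyphenyl)ethenyl]bicyclo[3.2.1]octane-2,8-dione (C4 epimers)
Product: 18 (1R,5S,6S,7S)-6-(3,5-dimethoxyphenyl)-7-(4-methoxyphenyl)-4-[(E)-2-(4-methoxyphenyl)ethenyl]bicyclo[3.2.1]oct-3-ene-2,8-dione, via trimethylsilyl enol ether 17 (not isolated)
Conditions: TMSOTf (1.3 equiv), Et3N (2 equiv), CH2Cl2, 0 °C; concentrate; Pd(OAc)2 (1.1 equiv), MeCN, rt
Reagents that add atoms: none
Why: Saegusa–Ito oxidation, in which enolisation can occur only towards C3 (C1 is a bridgehead and the C8 ketone has no enolisable α-hydrogen) and β-hydride elimination from the palladium enolate removes the C4 hydrogen of either epimer, should give the C3=C4 enone conjugated with the styryl group, so the C4 mixture converges.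

**Step 8**
Reactants: 18 (1R,5S,6S,7S)-6-(3,5-dimethoxyphenyl)-7-(4-methoxyphenyl)-4-[(E)-2-(4-methoxyphenyl)ethenyl]bicyclo[3.2.1]oct-3-ene-2,8-dione
Product: 19 (1R,5S,6S,7S)-6-(3,5-dihydroxyphenyl)-7-(4-hydroxyphenyl)-4-[(E)-2-(4-hydroxyphenyl)ethenyl]bicyclo[3.2.1]oct-3-ene-2,8-dione
Conditions: BBr3 (8 equiv), CH2Cl2, −78 to 0 °C; then ice water
Reagents that add atoms: none
Why: Lewis acid ether cleavage (BBr3 demethylation) of the four aryl methyl ethers through aryloxyboron bromides should free the phenols without touching a stereocentre, and the acidic, non-nucleophilic medium should spare the base-labile non-enolisable β-diketone.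

**Compound list**

1 | (R)-4-[(tert-butyldimethylsilyl)oxy]cyclopent-2-en-1-one | O=C1C=C[C@H](O[Si](C)(C)C(C)(C)C)C1 | starting material
2 | 4-methoxyphenylmagnesium bromide | COc1ccc([Mg]Br)cc1 | starting material
3 | (3S,4R)-4-[(tert-butyldimethylsilyl)oxy]-3-(4-methoxyphenyl)cyclopentan-1-one | O=C1C[C@@H](c2ccc(OC)cc2)[C@H](O[Si](C)(C)C(C)(C)C)C1 | intermediate
4 | (R)-4-(4-methoxyphenyl)cyclopent-2-en-1-one | O=C1C=C[C@H](c2ccc(OC)cc2)C1 | intermediate
5 | 3,5-dimethoxyphenylmagnesium chloride | COc1cc(OC)cc([Mg]Cl)c1 | starting material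
6 | chloromagnesium (3S,4R)-3-(3,5-dimethoxyphenyl)-4-(4-methoxyphenyl)cyclopent-1-en-1-olate | Cl[Mg]OC1=C[C@@H](c2cc(OC)cc(OC)c2)[C@H](c2ccc(OC)cc2)C1 | intermediate
7 | (3S,4R)-3-(3,5-dimethoxyphenyl)-4-(4-methoxyphenyl)cyclopent-1-en-1-yl trifluoromethanesulfonate | FC(F)(F)S(=O)(=O)OC1=C[C@@H](c2cc(OC)cc(OC)c2)[C@H](c2ccc(OC)cc2)C1 | intermediate
8 | 4-[(3S,4R)-3-(3,5-dimethoxyphenyl)-4-(4-methoxyphenyl)cyclopent-1-en-1-yl]morpholine | C1COCCN1C1=C[C@@H](c2cc(OC)cc(OC)c2)[C@H](c2ccc(OC)cc2)C1 | intermediate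
9 | (E)-4-methoxycinnamaldehyde | COc1ccc(/C=C/C=O)cc1 | starting material
10 | malonic acid | OC(=O)CC(=O)O | starting material
11 | (2E,4E)-5-(4-methoxyphenyl)penta-2,4-dienoic acid | COc1ccc(/C=C/C=C/C(=O)O)cc1 | intermediate
12 | (2E,4E)-5-(4-methoxyphenyl)penta-2,4-dienoyl chloride | COc1ccc(/C=C/C=C/C(=O)Cl)cc1 | intermediate
13 | 4-[(3S,4R)-3-(3,5-dimethoxyphenyl)-4-(4-methoxyphenyl)cyclopent-1-en-1-yl]-4-[(2E,4E)-5-(4-methoxyphenyl)penta-2,4-dienoyl]morpholin-4-ium chloride | O=C(/C=C/C=C/c1ccc(OC)cc1)[N+]1(CCOCC1)C1=C[C@@H](c2cc(OC)cc(OC)c2)[C@H](c2ccc(OC)cc2)C1.[Cl-] | intermediate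
14 | 4-{(2R,3S,4R)-3-(3,5-dimethoxyphenyl)-4-(4-methoxyphenyl)-2-[(E)-1-(4-methoxyphenyl)-5-oxopenta-1,4-dien-3-yl]cyclopentylidene}morpholin-4-ium chloride (iminium ketene, side-chain C3 epimers) | O=C=CC(/C=C/c1ccc(OC)cc1)[C@H]1C(=[N+]2CCOCC2)C[C@@H](c2ccc(OC)cc2)[C@@H]1c1cc(OC)cc(OC)c1.[Cl-] | intermediate
15 | C8 morpholin-4-ium-4-ylidene chloride of 16 (bicyclic iminium salt, C4 epimers) | O=C1CC(/C=C/c2ccc(OC)cc2)[C@H]2C(=[N+]3CCOCC3)[C@@H]1[C@@H](c1ccc(OC)cc1)[C@@H]2c1cc(OC)cc(OC)c1.[Cl-] | intermediate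
16 | (1R,5R,6S,7S)-6-(3,5-dimethoxyphenyl)-7-(4-methoxyphenyl)-4-[(E)-2-(4-methoxyphenyl)ethenyl]bicyclo[3.2.1]octane-2,8-dione (C4 epimers) | O=C1CC(/C=C/c2ccc(OC)cc2)[C@H]2C(=O)[C@@H]1[C@@H](c1ccc(OC)cc1)[C@@H]2c1cc(OC)cc(OC)c1 | intermediate
17 | C2 trimethylsilyl enol ether of 16 (2-trimethylsilyloxy-bicyclo[3.2.1]oct-2-en-8-one, C4 epimers) | C[Si](C)(C)OC1=CC(/C=C/c2ccc(OC)cc2)[C@H]2C(=O)[C@@H]1[C@@H](c1ccc(OC)cc1)[C@@H]2c1cc(OC)cc(OC)c1 | intermediate
18 | (1R,5S,6S,7S)-6-(3,5-dimethoxyphenyl)-7-(4-methoxyphenyl)-4-[(E)-2-(4-methoxyphenyl)ethenyl]bicyclo[3.2.1]oct-3-ene-2,8-dione | O=C1C=C(/C=C/c2ccc(OC)cc2)[C@H]2C(=O)[C@@H]1[C@@H](c1ccc(OC)cc1)[C@@H]2c1cc(OC)cc(OC)c1 | intermediate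
19 | (1R,5S,6S,7S)-6-(3,5-dihydroxyphenyl)-7-(4-hydroxyphenyl)-4-[(E)-2-(4-hydroxyphenyl)ethenyl]bicyclo[3.2.1]oct-3-ene-2,8-dione | O=C1C=C(/C=C/c2ccc(O)cc2)[C@H]2C(=O)[C@@H]1[C@@H](c1ccc(O)cc1)[C@@H]2c1cc(O)cc(O)c1 | target

**Step count**

Total steps: 8. Longest linear sequence: 6 (steps 1, 2, 3, 6, 7, 8).

**Steps most likely to fail**

Step 6. Three processes could divert it. The acid chloride carbonyl may acylate the enamine carbon directly, because the β-carbon is deactivated by conjugation with the styryl group. The enamine double bond may migrate before the first C–C bond forms, which would give the regioisomeric bicycle. C5 may epimerise through the more substituted enamine. The fallback replaces the acyl cascade by a conjugate addition–aldol annulation at the aldehyde oxidation level; it sets out from 4 and comes back at 16.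
- Copper-catalysed addition of 5 to 4 with Me3SiCl trapping (CuI, THF, −78 °C) should give [(3S,4R)-3-(3,5-dimethoxyphenyl)-4-(4-methoxyphenyl)cyclopent-1-en-1-yl]oxytrimethylsilane F1.
- Wittig reaction of 9 with (triphenylphosphoranylidene)acetaldehyde should give (2E,4E)-5-(4-methoxyphenyl)penta-2,4-dienal F2.
- Secondary-amine (iminium) catalysed Mukaiyama–Michael addition of F1 to F2, anti to the C6 aryl group, should give 3-[(1R,2S,3R)-2-(3,5-dimethoxyphenyl)-3-(4-methoxyphenyl)-5-oxocyclopentyl]-5-(4-methoxyphenyl)pent-4-enal F3.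
- Acid-catalysed intramolecular aldol addition (HCl, THF) from the only enol that can reach the aldehyde should close the bridge to (1R,5R,6S,7S)-2-hydroxy-6-(3,5-dimethoxyphenyl)-7-(4-methoxyphenyl)-4-[(E)-2-(4-methoxyphenyl)ethenyl]bicyclo[3.2.1]octan-8-one F4.
- Dess–Martin oxidation of F4 should deliver 16.

Step 3. The enamine double bond may migrate under the warm basic coupling conditions or through palladium hydride species, the enamine may hydrolyse on handling, and the triflate may be reduced. The fallback gives up the regiodefined coupling for a classical condensation and a late separation; it sets out from 4, comes back at 8 (as a mixture), and is purified at 16.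
- Copper-catalysed addition of 5 to 4 with aqueous quench should give (3R,4R)-3-(3,5-dimethoxyphenyl)-4-(4-methoxyphenyl)cyclopentan-1-one F5.
- Condensation with morpholine (TiCl4, toluene) should give 8 together with its double-bond isomer 4-[(3S,4R)-4-(3,5-dimethoxyphenyl)-3-(4-methoxyphenyl)cyclopent-1-en-1-yl]morpholine F6.
- The mixture is taken through step 6, and 16 is separated by chromatography from the regioisomer (1R,5R,6S,7S)-7-(3,5-dimethoxyphenyl)-6-(4-methoxyphenyl)-4-[(E)-2-(4-methoxyphenyl)ethenyl]bicyclo[3.2.1]octane-2,8-dione F7.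

Step 8. The freed resorcinol ring may undergo Lewis-acid-induced Friedel–Crafts attack on the C8 ketone or on the dienone, and the p-hydroxystyryl dienone may oligomerise in the boron-rich acidic medium. The fallback moves the demethylation ahead of the dienone and finishes under mild acid; it sets out from 16 and comes back at 19.
- BBr3 on the saturated dione 16 should give (1R,5R,6S,7S)-6-(3,5-dihydroxyphenyl)-7-(4-hydroxyphenyl)-4-[(E)-2-(4-hydroxyphenyl)ethenyl]bicyclo[3.2.1]octane-2,8-dione F8.
- Ac2O and pyridine should give its tetraacetate F9.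
- TMSOTf and Et3N should give the C2 trimethylsilyl enol ether of the tetraacetate F10.
- Pd(OAc)2 in MeCN should give the tetraacetate of 19 F11.
- HCl in methanol (from acetyl chloride, 0 °C) should remove the acetates to give 19.

**Further compounds**

F1 | step 6 | [(3S,4R)-3-(3,5-dimethoxyphenyl)-4-(4-methoxyphenyl)cyclopent-1-en-1-yl]oxytrimethylsilane | C[Si](C)(C)OC1=C[C@@H](c2cc(OC)cc(OC)c2)[C@H](c2ccc(OC)cc2)C1
F2 | step 6 | (2E,4E)-5-(4-methoxyphenyl)penta-2,4-dienal | COc1ccc(/C=C/C=C/C=O)cc1
F3 | step 6 | 3-[(1R,2S,3R)-2-(3,5-dimethoxyphenyl)-3-(4-methoxyphenyl)-5-oxocyclopentyl]-5-(4-methoxyphenyl)pent-4-enal (side-chain C3 epimers) | O=CCC(/C=C/c1ccc(OC)cc1)[C@H]1C(=O)C[C@@H](c2ccc(OC)cc2)[C@@H]1c1cc(OC)cc(OC)c1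
F4 | step 6 | (1R,5R,6S,7S)-2-hydroxy-6-(3,5-dimethoxyphenyl)-7-(4-methoxyphenyl)-4-[(E)-2-(4-methoxyphenyl)ethenyl]bicyclo[3.2.1]octan-8-one (C2 and C4 epimers) | OC1CC(/C=C/c2ccc(OC)cc2)[C@H]2C(=O)[C@@H]1[C@@H](c1ccc(OC)cc1)[C@@H]2c1cc(OC)cc(OC)c1
F5 | step 3 | (3R,4R)-3-(3,5-dimethoxyphenyl)-4-(4-methoxyphenyl)cyclopentan-1-one | O=C1C[C@@H](c2cc(OC)cc(OC)c2)[C@H](c2ccc(OC)cc2)C1
F6 | step 3 | 4-[(3S,4R)-4-(3,5-dimethoxyphenyl)-3-(4-methoxyphenyl)cyclopent-1-en-1-yl]morpholine | C1COCCN1C1=C[C@@H](c2ccc(OC)cc2)[C@H](c2cc(OC)cc(OC)c2)C1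
F7 | step 3 | (1R,5R,6S,7S)-7-(3,5-dimethoxyphenyl)-6-(4-methoxyphenyl)-4-[(E)-2-(4-methoxyphenyl)ethenyl]bicyclo[3.2.1]octane-2,8-dione (C4 epimers) | O=C1CC(/C=C/c2ccc(OC)cc2)[C@H]2C(=O)[C@@H]1[C@@H](c1cc(OC)cc(OC)c1)[C@@H]2c1ccc(OC)cc1
F8 | step 8 | (1R,5R,6S,7S)-6-(3,5-dihydroxyphenyl)-7-(4-hydroxyphenyl)-4-[(E)-2-(4-hydroxyphenyl)ethenyl]bicyclo[3.2.1]octane-2,8-dione (C4 epimers) | O=C1CC(/C=C/c2ccc(O)cc2)[C@H]2C(=O)[C@@H]1[C@@H](c1ccc(O)cc1)[C@@H]2c1cc(O)cc(O)c1
F9 | step 8 | tetraacetate of F8 | O=C1CC(/C=C/c2ccc(OC(C)=O)cc2)[C@H]2C(=O)[C@@H]1[C@@H](c1ccc(OC(C)=O)cc1)[C@@H]2c1cc(OC(C)=O)cc(OC(C)=O)c1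
F10 | step 8 | C2 trimethylsilyl enol ether of F9 | C[Si](C)(C)OC1=CC(/C=C/c2ccc(OC(C)=O)cc2)[C@H]2C(=O)[C@@H]1[C@@H](c1ccc(OC(C)=O)cc1)[C@@H]2c1cc(OC(C)=O)cc(OC(C)=O)c1
F11 | step 8 | tetraacetate of 19 | O=C1C=C(/C=C/c2ccc(OC(C)=O)cc2)[C@H]2C(=O)[C@@H]1[C@@H](c1ccc(OC(C)=O)cc1)[C@@H]2c1cc(OC(C)=O)cc(OC(C)=O)c1
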